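**Strategy**

Everything rests on cutting the C8–O4' aryl ether together with the benzylic C7–OH, the two bonds that one oxidative phenol coupling creates. The step exploits the free 4-OH of ring A para to C7 and the ring B oxygen O4' flanked by two methoxy groups, with C1', C3' and C5' blocked: a C8-centred sinapyl radical and an O-centred ring B radical can only join as C8–O4', and water then adds to C7 of the ring A quinone methide. The precursors are two unprotected phenols, (E)-sinapyl alcohol and dihydrosinapyl alcohol. Both stereocentres arise in this operation without absolute control, so the threo racemate is isolated and resolved.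

Key step: step 3

Remark: the target SMILES decodes to (7R,8R), the threo (syn) series; since radical coupling cannot fix absolute configuration, the route passes through racemates, written below as both enantiomers joined by a dot (locants 7–9: side chain of ring A; primed locants: ring B).

**Route**

Step 1
Reactants: 1 sinapaldehyde [(E)-3-(4-hydroxy-3,5-dimethoxyphenyl)prop-2-enal]
Product: 2 (E)-sinapyl alcohol [4-[(E)-3-hydroxyprop-1-enyl]-2,6-dimethoxyphenol]
Conditions: NaBH4, CeCl3·7H2O, MeOH, 0 °C; cold aq. NH4Cl work-up
Reagents that add atoms: none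
Why: Luche reduction, in which the cerium-activated carbonyl of the enal takes hydride from NaBH4 in a 1,2-sense, so that the (E)-alkene and the free phenol stay untouched and no stereocentre is formed.

Step 2
Reactants: 3 4-allyl-2,6-dimethoxyphenol
Product: 5 dihydrosinapyl alcohol [4-(3-hydroxypropyl)-2,6-dimethoxyphenol], via bis(9-BBN) adduct 4 (not isolated)
Conditions: 9-BBN (2.5 equiv), THF, 0 °C to rt; then aq. NaOH, 30% H2O2, 0 °C to rt
Reagents that add atoms: hydrogen peroxide, OO
Why: Hydroboration–oxidation, in which the bulky 9-BBN places boron on the terminal carbon of the allyl group (the phenol is expected to be borylated in passing, hence the excess) and alkaline peroxide turns the C–B bond into the primary alcohol and frees the phenol; no stereocentre is formed.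

Step 3
Reactants: 2 (E)-sinapyl alcohol; 5 dihydrosinapyl alcohol
Product: 7 racemic threo-1-(4-hydroxy-3,5-dimethoxyphenyl)-2-[4-(3-hydroxypropyl)-2,6-dimethoxyphenoxy]propane-1,3-diol, via quinone methide 6 (not isolated)
Conditions: laccase (Trametes versicolor, low loading), air (O2), acetone/NaOAc buffer pH 5 (1:4), rt; 2 (1 equiv) fed over 8 h into 5 (4 equiv); SiO2, then C18 HPLC (MeOH/H2O)
Reagents that add atoms: water, O
Why: The laccase, a multicopper oxidase that passes the electrons to O2, takes one electron and one proton from each phenol; the radical of 2 is delocalised into the propenyl chain and carries spin at C8, while the radical of 5 has C1', C3' and C5' occupied and can bond only through O4'. Radical–radical combination forms the C8–O4' ether and leaves the ring A p-quinone methide 6, to which water adds at C7 in a 1,6-sense, restoring the 4-hydroxy-3,5-dimethoxyphenyl ring and creating the benzylic hydroxyl. The closest known reaction type is the dehydrogenative 8-O-4' coupling of a monolignol with a phenol followed by quinone methide hydration, the chain-extension event of lignin formation; no ring is closed. C8 is formed without facial bias and is racemic, and C7 is set by substrate control when water attacks 6 next to the C8 aryloxy group, where the erythro pair is expected to be at least as abundant as the threo pair, so the threo (7R*,8R*) racemate is taken out by C18 chromatography. The step needs cross-coupling over the 8–8' self-coupling of 2 and over re-oxidation of the phenolic product; the substrate pair secures this because the radical of 5 has no carbon site for productive self-coupling and is kept in fourfold excess while 2 is fed slowly. The excess of 5 is recovered on silica.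

Step 4
Reactants: 7 racemic threo-1-(4-hydroxy-3,5-dimethoxyphenyl)-2-[4-(3-hydroxypropyl)-2,6-dimethoxyphenoxy]propane-1,3-diol
Product: 8 (1R,2R)-1-(4-hydroxy-3,5-dimethoxyphenyl)-2-[4-(3-hydroxypropyl)-2,6-dimethoxyphenoxy]propane-1,3-diol [the (7R,8R) target]
Conditions: preparative HPLC on amylose tris(3,5-dimethylphenylcarbamate)/silica, n-hexane/EtOH, rt
Reagents that add atoms: none
Why: Resolution of a racemate by enantioselective chromatography, in which the carbamate phase binds the two enantiomers through diastereomeric hydrogen-bond and π contacts so that they should elute apart, the (7R,8R) fraction being identified by comparing its ECD curve with the one computed for that configuration; no bond is made or broken, so C7 and C8 cannot scramble.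

**Compound list**

1 | sinapaldehyde, (E)-3-(4-hydroxy-3,5-dimethoxyphenyl)prop-2-enal | COc1cc(/C=C/C=O)cc(OC)c1O | starting material
2 | (E)-sinapyl alcohol, 4-[(E)-3-hydroxyprop-1-enyl]-2,6-dimethoxyphenol | COc1cc(/C=C/CO)cc(OC)c1O | intermediate
3 | 4-allyl-2,6-dimethoxyphenol | C=CCc1cc(OC)c(O)c(OC)c1 | starting material
4 | bis(9-BBN) adduct (not isolated): B-[3-(3,5-dimethoxy-4-{(9-borabicyclo[3.3.1]nonan-9-yl)oxy}phenyl)propyl]-9-borabicyclo[3.3.1]nonane | COc1cc(CCCB2C3CCCC2CCC3)cc(OC)c1OB1C2CCCC1CCC2 | intermediate
5 | dihydrosinapyl alcohol, 4-(3-hydroxypropyl)-2,6-dimethoxyphenol | COc1cc(CCCO)cc(OC)c1O | intermediate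
6 | racemic quinone methide (not isolated): 4-{3-hydroxy-2-[4-(3-hydroxypropyl)-2,6-dimethoxyphenoxy]propylidene}-2,6-dimethoxycyclohexa-2,5-dien-1-one, both enantiomers at C8 | COC1=CC(=C[C@@H](CO)Oc2c(OC)cc(CCCO)cc2OC)C=C(OC)C1=O.COC1=CC(=C[C@H](CO)Oc2c(OC)cc(CCCO)cc2OC)C=C(OC)C1=O | intermediate
7 | racemic threo (7R*,8R*) 8-O-4' ether: 1-(4-hydroxy-3,5-dimethoxyphenyl)-2-[4-(3-hydroxypropyl)-2,6-dimethoxyphenoxy]propane-1,3-diol, (1R,2R) and (1S,2S) enantiomers | COc1cc([C@@H](O)[C@@H](CO)Oc2c(OC)cc(CCCO)cc2OC)cc(OC)c1O.COc1cc([C@H](O)[C@H](CO)Oc2c(OC)cc(CCCO)cc2OC)cc(OC)c1O | intermediate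
8 | (1R,2R)-1-(4-hydroxy-3,5-dimethoxyphenyl)-2-[4-(3-hydroxypropyl)-2,6-dimethoxyphenoxy]propane-1,3-diol, the (7R,8R)-threo ether | COc1cc([C@@H](O)[C@@H](CO)Oc2c(OC)cc(CCCO)cc2OC)cc(OC)c1O | target

**Step count**

Total steps: 4. Longest linear sequence: 3 steps (1 → 2 → 7 → 8 through steps 1, 3 and 4; the branch 3 → 5 → 7 → 8 is equally long).

**Steps most likely to fail**

Step 3. Self-coupling of the sinapyl radical and further oxidation of the phenolic product may outrun the cross-coupling, and hydration of the quinone methide may run mainly into the erythro series.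

Fallback, setting out from 5 and returning at 8, so that step 4 is not needed. The ether and both stereocentres are built by an auxiliary-controlled ionic sequence instead of a radical one.
- The phenol of 5 is alkylated with the known reagent (S)-4-benzyl-3-(bromoacetyl)oxazolidin-2-one (K2CO3, acetone) to give the aryloxyacetyl imide F1.
- Its primary hydroxyl is capped (Ac2O, pyridine) to give the acetate F2.
- Bu2BOTf and iPr2NEt in CH2Cl2 at −78 °C form the (Z)-boron enolate F3.
- F3 adds to commercial 4-(benzyloxy)-3,5-dimethoxybenzaldehyde through a Zimmerman–Traxler chair on the face remote from the benzyl group of the auxiliary. After a pH 7 buffer/MeOH work-up this Evans syn aldol should give the (2S,3R) adduct F4, which has the threo arrangement of the target.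
- LiBH4 (excess, THF/MeOH, 0 °C) reduces the imide to the C9 alcohol with release of the auxiliary and cleaves the acetate, giving the benzyl ether F5.
- Hydrogenolysis (H2, Pd/C, EtOAc, rt) removes the benzyl group and gives 8.

Step 4. The enantiomers may fail to separate to baseline at preparative loading.

Fallback, setting out from 7 and returning at 8. The resolution is moved to covalent diastereomers.
- 7 is acylated at the phenol and at both primary hydroxyls with (1S)-camphanic chloride (3.3 equiv, pyridine, CH2Cl2, −20 °C), the hindered C7 hydroxyl being left free. This gives the (7R,8R) triscamphanate F6 and the (7S,8S) triscamphanate F7, which should separate on plain silica or by crystallisation.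
- Methanolysis of F6 (K2CO3, MeOH, rt) returns 8. Because the C7 hydroxyl is never acylated, no quinone methide can form from ring A during the basic cleavage.

Step 2. Consumption of borane by the phenol may leave the alkene partly unreacted, and the alkaline peroxide may attack the electron-rich ring.

Fallback, setting out from 2 and returning at 5. The side-chain alkene of 2 is hydrogenated (H2, 1 atm, Pd/C, EtOAc, rt), which gives 5 directly, so that no new compound arises (entry F0).

**Further compounds**

F1 | step 3 | (S)-4-benzyl-3-{2-[4-(3-hydroxypropyl)-2,6-dimethoxyphenoxy]acetyl}oxazolidin-2-one | COc1cc(CCCO)cc(OC)c1OCC(=O)N1[C@@H](Cc2ccccc2)COC1=O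
F2 | step 3 | 3-{4-[2-((S)-4-benzyl-2-oxooxazolidin-3-yl)-2-oxoethoxy]-3,5-dimethoxyphenyl}propyl acetate | COc1cc(CCCOC(C)=O)cc(OC)c1OCC(=O)N1[C@@H](Cc2ccccc2)COC1=O
F3 | step 3 | (Z)-dibutylboron enolate of F2 | CCCCB(CCCC)O/C(=C\Oc1c(OC)cc(CCCOC(C)=O)cc1OC)N1[C@@H](Cc2ccccc2)COC1=O
F4 | step 3 | (4S)-3-[(2S,3R)-2-{4-[3-(acetyloxy)propyl]-2,6-dimethoxyphenoxy}-3-[4-(benzyloxy)-3,5-dimethoxyphenyl]-3-hydroxypropanoyl]-4-benzyloxazolidin-2-one | COc1cc([C@@H](O)[C@@H](C(=O)N2[C@@H](Cc3ccccc3)COC2=O)Oc2c(OC)cc(CCCOC(C)=O)cc2OC)cc(OC)c1OCc1ccccc1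
F5 | step 3 | (1R,2R)-1-[4-(benzyloxy)-3,5-dimethoxyphenyl]-2-[4-(3-hydroxypropyl)-2,6-dimethoxyphenoxy]propane-1,3-diol | COc1cc([C@@H](O)[C@@H](CO)Oc2c(OC)cc(CCCO)cc2OC)cc(OC)c1OCc1ccccc1
F6 | step 4 | (7R,8R)-4,9,9'-tris-O-[(1S)-camphanoyl] derivative of 8 | COc1cc([C@@H](O)[C@@H](COC(=O)[C@@]23CC[C@@](C)(C(=O)O2)C3(C)C)Oc4c(OC)cc(CCCOC(=O)[C@@]56CC[C@@](C)(C(=O)O5)C6(C)C)cc4OC)cc(OC)c1OC(=O)[C@@]78CC[C@@](C)(C(=O)O7)C8(C)C
F7 | step 4 | (7S,8S)-4,9,9'-tris-O-[(1S)-camphanoyl] diastereomer of F6 | COc1cc([C@H](O)[C@H](COC(=O)[C@@]23CC[C@@](C)(C(=O)O2)C3(C)C)Oc4c(OC)cc(CCCOC(=O)[C@@]56CC[C@@](C)(C(=O)O5)C6(C)C)cc4OC)cc(OC)c1OC(=O)[C@@]78CC[C@@](C)(C(=O)O7)C8(C)C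
F0 | step 2 | none | none
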